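**Plan**

- Locants: ring C5 (bears the C4 side chain), C6 (OH), C7 (bears the C11 acrylic acid), C8 (O-acyl), C9 (CH2), C10 (CH3 and vinyl); β is the face of the C10 methyl, α the face of the C10 vinyl.
- Cuts: the C8 ester (formed with inversion), the C11 acrylate (from an acetyl group, from C7–Br), the side-chain hydroxyl on C4 (allylic oxidation), C4=CH2 (from a lactone carbonyl), then the ring bonds C8–C9 and C5–C10 in one [4+2] cycloaddition.
- Enabling feature: O–C8–C7–C6–C5–C4 (the C8 oxygen, three ring carbons and a C4 that can be a carbonyl) is the O1–C6=C5–C4=C3–C2(=O) chain of a 2-pyrone, and C9–C10(CH3)(vinyl) is a 1,1-disubstituted alkene. A flat 5-bromo-2-pyrone-3-carboxylate and 2-methylbut-1-en-3-yne (ethynyl as masked vinyl) therefore give the carbocycle as a 2-oxabicyclo[2.2.2]octenone.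
- Forward order: cycloaddition, removal of the activating ester at the bridgehead, alkyne to vinyl, lactone opened with MeLi and methylenated, C7 acetyl, C6 oxygen by conjugate borylation, enol triflate, C8 inversion with esterification, carbonylation, allylic oxidation, fluoride deprotection.
- Stereochemistry: the chiral copper bis(oxazoline) catalyst fixes the pyrone face (C5, C8) and the endo ethynyl group fixes C10; the β-face groups left by the lactone bridge steer boron to C6α and leave the C7 acetyl equatorial; C8 is inverted by SN2.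

Key step: step 1

Assumption: the bromopyrone ester used in step 1 is taken from a catalogue, and the ligand antipode that opens the pyrone face drawn for the cycloadduct is fixed in a first trial.

**Route**

Step 1
Reactants: 1 methyl 5-bromo-2-oxo-2H-pyran-3-carboxylate; 2 2-methylbut-1-en-3-yne
Product: 3 methyl 6-bromo-8-ethynyl-8-methyl-3-oxo-2-oxabicyclo[2.2.2]oct-5-ene-4-carboxylate, ethynyl endo (on the side of the C=C bridge, away from the lactone bridge); bicyclic C1, C4 and C8 are target C8, C5 and C10
Conditions: Cu(OTf)2 (10 mol%), tBu-BOX [2,2'-(propane-2,2-diyl)bis(4-tert-butyl-4,5-dihydrooxazole)] (11 mol%, the antipode that furnishes 3 as drawn), 4 Å MS, CH2Cl2, 2 (5 equiv), sealed vessel, −20 °C → rt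
Reagents that add atoms: none
Why: Proposed new method: Cu(OTf)2 and the bis(oxazoline) chelate the lactone and ester carbonyls of 1, which lowers the pyrone LUMO, so that the CH2 terminus of 2 bonds to pyrone C6 (target C8) while the fully substituted carbon, which carries propargylic cation character, closes on C3 (target C5) in an asynchronous suprafacial inverse-electron-demand [4+2] cycloaddition. The closest known reaction type is the chiral copper bis(oxazoline)-catalysed inverse-demand Diels–Alder reaction of 3-carboalkoxy-2-pyrones with enol ethers and styrene-type alkenes, which has not been shown with a conjugated enyne as the 2π partner. The one new carbocycle, the cyclohexene C5–C10, is closed by this [4+2] mode as part of a 2-oxabicyclo[2.2.2]octenone whose lactone bridge keeps CO2 in the molecule. C8 and C5 are set together because both new bonds form on one face of the flat pyrone, the face being chosen by the tert-butyl groups of the ligand, and C10 is set by the endo placement of the ethynyl group (secondary overlap with the diene, methyl exo). The step needs regio-, site- and periselectivity: the polarisation of the chelated pyrone (C6 electrophilic) and of 2 (CH2 nucleophilic) secures the C8–C9 and C5–C10 pairing, the alkene of 2 is more nucleophilic than its alkyne, and a propargylic cation cannot close through its allenyl terminus, which rules out the fused adduct that a 1,3-diene could give.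

Step 2
Reactants: 3 bicyclic lactone methyl ester
Product: 4 6-bromo-8-ethynyl-8-methyl-3-oxo-2-oxabicyclo[2.2.2]oct-5-ene-4-carboxylic acid (configuration as in 3)
Conditions: LiI (3 equiv), EtOAc, reflux; then 1 M HCl
Reagents that add atoms: none
Why: SN2 dealkylation of the methyl ester by iodide; the lactone is not cleaved in the same way because its O-bearing carbon is a bridgehead, and the malonic half-acid should be stable because enolisation toward the bridgehead is not possible.

Step 3
Reactants: 4 bridgehead carboxylic acid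
Product: 7 6-bromo-8-ethynyl-8-methyl-2-oxabicyclo[2.2.2]oct-5-en-3-one (bridgehead H in place of CO2H, ethynyl endo), via acid chloride 5 (not isolated), via thiohydroxamate ester 6 (not isolated)
Conditions: (COCl)2, cat. DMF, CH2Cl2, 0 °C → rt; then 2-mercaptopyridine N-oxide sodium salt (C5H4NNaOS), cat. DMAP, PhH; then t-BuSH, hν (tungsten lamp), rt
Reagents that add atoms: none
Why: Barton radical decarboxylation; the bridgehead radical cannot invert, so hydrogen-atom transfer from the thiol puts H where the carboxyl was and C5 keeps its configuration (lactone carbonyl, the future C4, cis to the C8–O bridge).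

Step 4
Reactants: 7 ethynyl lactone
Product: 8 6-bromo-8-methyl-8-vinyl-2-oxabicyclo[2.2.2]oct-5-en-3-one (vinyl endo)
Conditions: H2 (1 atm), Pd/CaCO3 poisoned with Pb(OAc)2 (Lindlar catalyst), quinoline, EtOAc, rt
Reagents that add atoms: none
Why: Lindlar semihydrogenation of the terminal alkyne, which should leave the trisubstituted bromoalkene untouched; it is done at room temperature and the next step is cold, because an endo vinyl group on this bicycle could undergo Cope rearrangement on heating.

Step 5
Reactants: 8 vinyl lactone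
Product: 10 hydroxy ketone, cyclohex-6-ene with 5β-acetyl, 7-bromo, 8β-hydroxy, 10β-methyl, 10α-vinyl (used crude), via lithium hemiketalate 9 (not isolated)
Conditions: MeLi (1.1 equiv), THF, −78 °C; then AcOH, −78 °C
Reagents that add atoms: methyllithium [Li]C
Why: Mono-addition of an organolithium to a lactone; the bridged lithium hemiketalate should not collapse at −78 °C, so no second addition occurs, the bridgehead C5–H cannot be enolised, and protonation opens the ring to the methyl ketone and the free 8β-hydroxyl.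

Step 6
Reactants: 10 hydroxy ketone
Product: 11 cyclohex-6-ene with 5β-isopropenyl, 7-bromo, 8β-hydroxy, 10β-methyl, 10α-vinyl
Conditions: Zn, CH2Br2, TiCl4 (Lombardo reagent, preformed), THF/CH2Cl2, 0 °C → rt
Reagents that add atoms: dibromomethane BrCBr
Why: Lombardo methylenation, chosen as a non-basic olefination because the β,γ-unsaturated ketone has a doubly activated C5–H that a Wittig ylide could epimerise or move into conjugation.

Step 7
Reactants: 11 allylic alcohol
Product: 12 8β-O-triethylsilyl ether of 11
Conditions: Et3SiCl, imidazole, CH2Cl2, 0 °C → rt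
Reagents that add atoms: chlorotriethylsilane CC[Si](Cl)(CC)CC
Why: Standard silylation of the only hydroxyl; the triethylsilyl group is chosen so that it can later be removed in the presence of a tert-butyldimethylsilyl ether.

Step 8
Reactants: 12 alkenyl bromide
Product: 14 enone, cyclohex-6-ene with 7-acetyl, 5β-isopropenyl, 8β-OSiEt3, 10β-methyl, 10α-vinyl, via ethoxydiene 13 (not isolated)
Conditions: Pd(PPh3)4 (5 mol%), tributyl(1-ethoxyvinyl)stannane, toluene, 90 °C; then 5% aq. oxalic acid, THF, 0 °C
Reagents that add atoms: tributyl(1-ethoxyvinyl)stannane CCCC[Sn](CCCC)(CCCC)C(=C)OCC; water O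
Why: Stille coupling of the alkenyl bromide with an acetyl anion equivalent, followed by mild enol ether hydrolysis that the silyl ether should survive.

Step 9
Reactants: 14 enone
Product: 16 β-hydroxy ketone, cyclohexane with 6α-hydroxy, 7β-acetyl, 5β-isopropenyl, 8β-OSiEt3, 10β-methyl, 10α-vinyl, via C6α-boronate 15 (not isolated)
Conditions: CuCl (5 mol%), NaOtBu (10 mol%), Xantphos (5 mol%), B2pin2 (1.2 equiv), MeOH (2 equiv), THF, rt; then 30% H2O2, NaHCO3, THF/H2O, 0 °C
Reagents that add atoms: bis(pinacolato)diboron CC1(C)OB(OC1(C)C)B1OC(C)(C)C(C)(C)O1 (boron of 15); hydrogen peroxide OO (oxygen of 16)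
Why: Copper-catalysed conjugate borylation of the enone and C–B oxidation with retention; boron should add to C6 from the α-face, away from the adjacent β-isopropenyl group and the β groups on C8 and C10, and C7 is protonated (or equilibrated) so that the acetyl group is equatorial and trans to the C6 substituent, while the unactivated vinyl and isopropenyl groups do not react.

Step 10
Reactants: 16 β-hydroxy ketone
Product: 17 6α-O-tert-butyldimethylsilyl ether of 16
Conditions: tBuMe2SiOTf, 2,6-lutidine, CH2Cl2, −78 → 0 °C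
Reagents that add atoms: tert-butyldimethylsilyl triflate CC(C)(C)[Si](C)(C)OS(=O)(=O)C(F)(F)F
Why: Silylation of a hindered secondary alcohol with a silyl triflate under non-nucleophilic base, which also removes the risk of retro-aldol or dehydration of the β-hydroxy ketone.

Step 11
Reactants: 17 methyl ketone
Product: 19 enol triflate, 7β-[1-(trifluoromethylsulfonyloxy)vinyl] with 6α-OSitBuMe2 and 8β-OSiEt3, via potassium enolate 18 (not isolated)
Conditions: KN(SiMe3)2 (1.1 equiv), THF, −78 °C; then PhNTf2, −78 → 0 °C; aq. NH4Cl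
Reagents that add atoms: N-phenylbis(trifluoromethanesulfonimide) O=S(=O)(N(c1ccccc1)S(=O)(=O)C(F)(F)F)C(F)(F)F
Why: Kinetic deprotonation at the methyl group (the tertiary C7–H is flanked by two silyloxy carbons) and O-triflation of the enolate, which fixes C7 so that it can no longer epimerise.

Step 12
Reactants: 19 bis-silyl ether
Product: 20 8β-alcohol, 7β-[1-(trifluoromethylsulfonyloxy)vinyl], 6α-OSitBuMe2
Conditions: HF·pyridine, pyridine, THF, 0 °C
Reagents that add atoms: none
Why: Selective cleavage of the triethylsilyl ether beside the bulkier tert-butyldimethylsilyl ether with buffered HF; doing it at the enol triflate stage means no ester is present that the cis 8β-hydroxyl could attack.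

Step 13
Reactants: 21 ethyl 2-(hydroxymethyl)prop-2-enoate
Product: 22 ethyl 2-{[tert-butyl(dimethyl)silyl]oxymethyl}prop-2-enoate
Conditions: tBuMe2SiCl, imidazole, CH2Cl2, rt
Reagents that add atoms: tert-butyldimethylsilyl chloride CC(C)(C)[Si](C)(C)Cl
Why: Standard silylation of the primary allylic alcohol so that it cannot compete as the alcohol partner in the later esterification.

Step 14
Reactants: 22 silyl ether ester
Product: 23 2-{[tert-butyl(dimethyl)silyl]oxymethyl}prop-2-enoic acid
Conditions: LiOH·H2O, THF/H2O, 0 °C → rt; then 1 M HCl to pH 4, 0 °C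
Reagents that add atoms: lithium hydroxide [Li+].[OH-]
Why: Saponification of the ethyl ester under conditions mild enough to keep the primary silyl ether.

Step 15
Reactants: 20 8β-alcohol; 23 silyloxymethyl acrylic acid
Product: 24 8α-ester, cyclohexane with 8α-O-acyl (2-{[tert-butyl(dimethyl)silyl]oxymethyl}acryloyl), 7β-[1-(trifluoromethylsulfonyloxy)vinyl], 6α-OSitBuMe2, 5β-isopropenyl
Conditions: PPh3, DIAD, toluene, 0 °C → rt
Reagents that add atoms: none
Why: Mitsunobu esterification; SN2 displacement of the oxyphosphonium by the carboxylate inverts C8 from β to α, helped by the axial leaving group whose departure relieves the 1,3-diaxial contact with the C10 methyl group.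

Step 16
Reactants: 24 enol triflate
Product: 25 as 24 but with 7β-[1-(2-trimethylsilylethoxycarbonyl)vinyl]
Conditions: Pd(OAc)2 (10 mol%), PPh3 (20 mol%), CO (1 atm), Me3SiCH2CH2OH (5 equiv), Et3N, DMF, 50 °C
Reagents that add atoms: carbon monoxide [C-]#[O+]; 2-(trimethylsilyl)ethanol C[Si](C)(C)CCO
Why: Palladium-catalysed alkoxycarbonylation of the alkenyl triflate gives the 2-substituted acrylate directly as an ester that fluoride can cleave.

Step 17
Reactants: 25 isopropenyl compound
Product: 26 as 25 but with 5β-(3-hydroxyprop-1-en-2-yl)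
Conditions: SeO2 (0.5 equiv), t-BuOOH (5.5 M in decane, 2 equiv), CH2Cl2, 0 °C → rt
Reagents that add atoms: selenium dioxide O=[Se]=O (oxygen carrier); tert-butyl hydroperoxide CC(C)(C)OO
Why: Selenium dioxide allylic oxidation (ene reaction then [2,3]-shift) should be confined to the isopropenyl group, the only electron-rich alkene with allylic hydrogens (the vinyl group sits on a quaternary carbon, the acrylates are electron-poor), and should prefer its CH3 over the ring CH.

Step 18
Reactants: 26 tris-silyl precursor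
Product: 27 target hydroxy acid, cyclohexane with 5β-(3-hydroxyprop-1-en-2-yl), 6α-OH, 7β-(1-carboxyvinyl), 8α-[2-(hydroxymethyl)acryloyloxy], 10β-methyl, 10α-vinyl
Conditions: TASF [(Me2N)3S][Me3SiF2] (5 equiv), DMF, 0 °C → rt; NaH2PO4 buffer (pH 4–5) work-up, 0 °C
Reagents that add atoms: none
Why: Fluoride cleaves the silylethyl ester (β-elimination to ethene) and both silyl ethers; the unhindered Me3Si of the ester should react before the hindered C6 silyl ether, so the acid is a carboxylate when the C6 hydroxyl appears and should not lactonise, and the work-up is kept cold and only weakly acidic for the same reason.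

**Compound list**

1 | methyl 5-bromo-2-oxo-2H-pyran-3-carboxylate | COC(=O)C1=CC(Br)=COC1=O | starting material
2 | 2-methylbut-1-en-3-yne | C=C(C)C#C | starting material
3 | methyl 6-bromo-8-ethynyl-8-methyl-3-oxo-2-oxabicyclo[2.2.2]oct-5-ene-4-carboxylate (ethynyl endo) | C#C[C@]1(C)C[C@H]2OC(=O)[C@]1(C(=O)OC)C=C2Br | intermediate
4 | 6-bromo-8-ethynyl-8-methyl-3-oxo-2-oxabicyclo[2.2.2]oct-5-ene-4-carboxylic acid | C#C[C@]1(C)C[C@H]2OC(=O)[C@]1(C(=O)O)C=C2Br | intermediate
5 | acid chloride of 4 | C#C[C@]1(C)C[C@H]2OC(=O)[C@]1(C(=O)Cl)C=C2Br | intermediate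
6 | 2-thioxopyridin-1(2H)-yl ester of 4 (thiohydroxamate ester) | C#C[C@]1(C)C[C@H]2OC(=O)[C@]1(C(=O)ON3C=CC=CC3=S)C=C2Br | intermediate
7 | 6-bromo-8-ethynyl-8-methyl-2-oxabicyclo[2.2.2]oct-5-en-3-one (ethynyl endo) | C#C[C@]1(C)C[C@H]2OC(=O)[C@@H]1C=C2Br | intermediate
8 | 6-bromo-8-methyl-8-vinyl-2-oxabicyclo[2.2.2]oct-5-en-3-one (vinyl endo) | C=C[C@]1(C)C[C@H]2OC(=O)[C@@H]1C=C2Br | intermediate
9 | lithium 6-bromo-3,8-dimethyl-8-vinyl-2-oxabicyclo[2.2.2]oct-5-en-3-olate (hemiketal carbon not controlled) | C=C[C@]1(C)C[C@H]2OC(C)([O-])[C@@H]1C=C2Br.[Li+] | intermediate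
10 | cyclohex-6-ene: 5β-acetyl, 7-bromo, 8β-hydroxy, 10β-methyl, 10α-vinyl | C=C[C@]1(C)C[C@@H](O)C(Br)=C[C@H]1C(C)=O | intermediate
11 | cyclohex-6-ene: 5β-isopropenyl, 7-bromo, 8β-hydroxy, 10β-methyl, 10α-vinyl | C=C[C@]1(C)C[C@@H](O)C(Br)=C[C@H]1C(C)=C | intermediate
12 | 8β-O-triethylsilyl ether of 11 | C=C[C@]1(C)C[C@@H](O[Si](CC)(CC)CC)C(Br)=C[C@H]1C(C)=C | intermediate
13 | cyclohex-6-ene: 7-(1-ethoxyvinyl), 5β-isopropenyl, 8β-OSiEt3, 10β-methyl, 10α-vinyl | C=C[C@]1(C)C[C@@H](O[Si](CC)(CC)CC)C(C(=C)OCC)=C[C@H]1C(C)=C | intermediate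
14 | cyclohex-6-ene: 7-acetyl, 5β-isopropenyl, 8β-OSiEt3, 10β-methyl, 10α-vinyl | C=C[C@]1(C)C[C@@H](O[Si](CC)(CC)CC)C(C(C)=O)=C[C@H]1C(C)=C | intermediate
15 | cyclohexane: 6α-(pinacolboryl), 7β-acetyl, 5β-isopropenyl, 8β-OSiEt3, 10β-methyl, 10α-vinyl | C=C[C@]1(C)C[C@@H](O[Si](CC)(CC)CC)[C@@H](C(C)=O)[C@H](B2OC(C)(C)C(C)(C)O2)[C@H]1C(C)=C | intermediate
16 | cyclohexane: 6α-hydroxy, 7β-acetyl, 5β-isopropenyl, 8β-OSiEt3, 10β-methyl, 10α-vinyl | C=C[C@]1(C)C[C@@H](O[Si](CC)(CC)CC)[C@@H](C(C)=O)[C@H](O)[C@H]1C(C)=C | intermediate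
17 | 6α-O-tert-butyldimethylsilyl ether of 16 | C=C[C@]1(C)C[C@@H](O[Si](CC)(CC)CC)[C@@H](C(C)=O)[C@H](O[Si](C)(C)C(C)(C)C)[C@H]1C(C)=C | intermediate
18 | potassium enolate of 17 (terminal, toward CH3) | C=C[C@]1(C)C[C@@H](O[Si](CC)(CC)CC)[C@@H](C(=C)[O-])[C@H](O[Si](C)(C)C(C)(C)C)[C@H]1C(C)=C.[K+] | intermediate
19 | cyclohexane: 7β-[1-(triflyloxy)vinyl], 6α-OSitBuMe2, 8β-OSiEt3, 5β-isopropenyl, 10β-methyl, 10α-vinyl | C=C[C@]1(C)C[C@@H](O[Si](CC)(CC)CC)[C@@H](C(=C)OS(=O)(=O)C(F)(F)F)[C@H](O[Si](C)(C)C(C)(C)C)[C@H]1C(C)=C | intermediate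
20 | 8β-alcohol from 19 | C=C[C@]1(C)C[C@@H](O)[C@@H](C(=C)OS(=O)(=O)C(F)(F)F)[C@H](O[Si](C)(C)C(C)(C)C)[C@H]1C(C)=C | intermediate
21 | ethyl 2-(hydroxymethyl)prop-2-enoate | CCOC(=O)C(=C)CO | starting material
22 | ethyl 2-{[tert-butyl(dimethyl)silyl]oxymethyl}prop-2-enoate | CCOC(=O)C(=C)CO[Si](C)(C)C(C)(C)C | intermediate
23 | 2-{[tert-butyl(dimethyl)silyl]oxymethyl}prop-2-enoic acid | OC(=O)C(=C)CO[Si](C)(C)C(C)(C)C | intermediate
24 | cyclohexane: 8α-O-(2-{[tert-butyl(dimethyl)silyl]oxymethyl}acryloyl), 7β-[1-(triflyloxy)vinyl], 6α-OSitBuMe2, 5β-isopropenyl, 10β-methyl, 10α-vinyl | C=C[C@]1(C)C[C@H](OC(=O)C(=C)CO[Si](C)(C)C(C)(C)C)[C@@H](C(=C)OS(=O)(=O)C(F)(F)F)[C@H](O[Si](C)(C)C(C)(C)C)[C@H]1C(C)=C | intermediate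
25 | as 24 with 7β-[1-(2-trimethylsilylethoxycarbonyl)vinyl] | C=C[C@]1(C)C[C@H](OC(=O)C(=C)CO[Si](C)(C)C(C)(C)C)[C@@H](C(=C)C(=O)OCC[Si](C)(C)C)[C@H](O[Si](C)(C)C(C)(C)C)[C@H]1C(C)=C | intermediate
26 | as 25 with 5β-(3-hydroxyprop-1-en-2-yl) | C=C[C@]1(C)C[C@H](OC(=O)C(=C)CO[Si](C)(C)C(C)(C)C)[C@@H](C(=C)C(=O)OCC[Si](C)(C)C)[C@H](O[Si](C)(C)C(C)(C)C)[C@H]1C(=C)CO | intermediate
27 | CNP0509685.1: cyclohexane with 5β-(3-hydroxyprop-1-en-2-yl), 6α-OH, 7β-(1-carboxyvinyl), 8α-[2-(hydroxymethyl)acryloyloxy], 10β-methyl, 10α-vinyl | C=C[C@]1(C)C[C@H](OC(=O)C(=C)CO)[C@@H](C(=C)C(=O)O)[C@H](O)[C@H]1C(=C)CO | target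

**Count and risks**

Total steps: 18. Longest linear sequence: 16 (steps 1–12 and 15–18); steps 13–14 make the side-chain acid.

Step 1 (proposed new method). The enyne is a weak π-nucleophile, so turnover may be slow; the cationic intermediate may lose a proton (ene-type adduct) instead of closing; endo/exo or facial control may be poor. Fallback by known chemistry, setting out from 2: 2 and 3,5-dibromo-2H-pyran-2-one F1 (bought) are heated in toluene in a sealed tube at about 100 °C. The thermal [4+2] cycloaddition typical of this ambiphilic pyrone should give the racemic 4,6-dibromo-8-ethynyl-8-methyl-2-oxabicyclo[2.2.2]oct-5-en-3-one F2. Zinc in acetic acid (chosen over a tin hydride because of the alkyne) removes only the bridgehead bromine next to the lactone carbonyl and gives the racemic bromo lactone F3. This is resolved by preparative chromatography on a chiral stationary phase, and the required enantiomer is 7, where the route continues at step 4.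

Step 15. The hindered axial 8β-hydroxyl may fail to form the oxyphosphonium, or the activated alcohol may undergo E2 elimination toward C7 or C9 instead of substitution. Fallback, setting out from 20: inversion is separated from acylation. Tf2O and pyridine at −20 °C give the 8β-triflate F4. Bu4NNO2 in DMF displaces it with inversion to the 8α-nitrite ester F5, which hydrolyses on aqueous work-up to the 8α-alcohol F6 (Lattrell–Dax inversion). Yamaguchi esterification of F6 with 23 (2,4,6-trichlorobenzoyl chloride, Et3N, DMAP), with retention, gives 24.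

Step 9. Boron may add with poor facial selectivity at C6, the protonation at C7 may be unselective, or the β-hydroxy ketone may eliminate or undergo retro-aldol cleavage under the basic oxidation. Fallback, setting out from 14: nucleophilic epoxidation (t-BuOOH, DBU, CH2Cl2) should attack C6 from the α-face and give the 6α,7α-epoxy ketone F7. Reductive opening with SmI2 in THF/MeOH at −78 °C cleaves the C7–O bond next to the ketone and gives 16, with C7 set by protonation of the samarium enolate held by the neighbouring alkoxide (or by later equilibration to the equatorial acetyl).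

**Further compounds**

F1 | step 1 | 3,5-dibromo-2H-pyran-2-one | O=C1OC=C(Br)C=C1Br
F2 | step 1 | racemic 4,6-dibromo-8-ethynyl-8-methyl-2-oxabicyclo[2.2.2]oct-5-en-3-one (ethynyl endo; one enantiomer drawn) | C#C[C@]1(C)C[C@H]2OC(=O)[C@]1(Br)C=C2Br
F3 | step 1 | racemic 6-bromo-8-ethynyl-8-methyl-2-oxabicyclo[2.2.2]oct-5-en-3-one (racemate of 7; one enantiomer drawn) | C#C[C@]1(C)C[C@H]2OC(=O)[C@@H]1C=C2Br
F4 | step 15 | 8β-triflate of 20 | C=C[C@]1(C)C[C@@H](OS(=O)(=O)C(F)(F)F)[C@@H](C(=C)OS(=O)(=O)C(F)(F)F)[C@H](O[Si](C)(C)C(C)(C)C)[C@H]1C(C)=C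
F5 | step 15 | 8α-nitrite ester | C=C[C@]1(C)C[C@H](ON=O)[C@@H](C(=C)OS(=O)(=O)C(F)(F)F)[C@H](O[Si](C)(C)C(C)(C)C)[C@H]1C(C)=C
F6 | step 15 | 8α-alcohol (C8 epimer of 20) | C=C[C@]1(C)C[C@H](O)[C@@H](C(=C)OS(=O)(=O)C(F)(F)F)[C@H](O[Si](C)(C)C(C)(C)C)[C@H]1C(C)=C
F7 | step 9 | 6α,7α-epoxide of 14 (7-acetyl, 8β-OSiEt3, 5β-isopropenyl) | C=C[C@]1(C)C[C@@H](O[Si](CC)(CC)CC)[C@]2(C(C)=O)O[C@@H]2[C@H]1C(C)=C
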